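**Plan**

1. Ring B is a 2-aryloxyresorcinol. Its ether carbon lies between the two C–OH carbons and para to the carbinol chain, so it is C2 of a 5-substituted cyclohexane-1,3-dione (dihydro ring B). The first cut is the ether bond O–C(ring B) of the 22-membered ring, made at that dihydro oxidation level.
2. C2 of the dione is normally nucleophilic. As a 2-diazo-1,3-dione it becomes an electrophilic rhodium carbenoid (polarity reversal) and can bond to the nucleophilic oxygen of ring A, a 5-alkylresorcinol with two equivalent OH groups. Ring B is aromatised afterwards by loss of two hydrogens.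
3. Further cuts: the dione ring (Michael–Claisen annulation of a γ-silyloxy enone with a malonate), the enone C=C (cross-metathesis), the chain bonds at the epichlorohydrin unit, and the aryl–alkyl bond of ring A (Grignard couplings with 1,12-dibromododecane).
4. Forward order: ring A plus C12 chain, (R)-epoxide, allylic alcohol, enone, carbocyclic dione (future ring B), diazo compound, macrocyclic ether ring, aromatisation of ring B, desilylation.
5. The single (R) carbinol centre comes from (R)-epichlorohydrin and is not touched again.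

Key step: step 9

Remark: in the 22-membered ring both benzene rings are taken to rotate freely, so there is no planar chirality and the two hydroxyls of ring A lead to one and the same macrocycle.

**Route**

Step 1
Reactants: 1 1,3-bis(benzyloxy)-5-bromobenzene; 2 1,12-dibromododecane
Product: 4 1,3-bis(benzyloxy)-5-(12-bromododecyl)benzene, via aryl Grignard reagent 3 (not isolated)
Conditions: Mg, THF, 50 °C; then added to 2 (3 equiv), Li2CuCl4 (3 mol%), THF, 0 °C to rt
Reagents that add atoms: none
Why: Copper-catalysed Kumada-type (Kochi) coupling of an aryl Grignard reagent with a primary alkyl bromide is reliable, and the excess of the symmetrical dibromide should keep double arylation low.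

Step 2
Reactants: 4 1,3-bis(benzyloxy)-5-(12-bromododecyl)benzene; 5 (R)-epichlorohydrin
Product: 8 (2R)-2-{13-[3,5-bis(benzyloxy)phenyl]tridecyl}oxirane, via alkyl Grignard reagent 6 (not isolated), via chlorohydrin 7 (not isolated)
Conditions: Mg, THF, 50 °C; CuI (10 mol%), 5, THF, −40 to 0 °C; then aq. NaOH, THF/MeOH, rt
Reagents that add atoms: none
Why: CuI-catalysed Grignard opening of epichlorohydrin occurs at the unsubstituted epoxide carbon, and Williamson ring closure of the chlorohydrin displaces chloride at the primary carbon, so the stereocentre is never a reaction site and the (R) configuration of 5 is carried into 8.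

Step 3
Reactants: 8 (2R)-2-{13-[3,5-bis(benzyloxy)phenyl]tridecyl}oxirane
Product: 9 (3R)-16-[3,5-bis(benzyloxy)phenyl]hexadec-1-en-3-ol
Conditions: Me3S+ I− (4 equiv), n-BuLi (3.9 equiv), THF, −10 °C to rt
Reagents that add atoms: trimethylsulfonium iodide, C[S+](C)C.[I-]
Why: Excess dimethylsulfonium methylide (the Corey–Chaykovsky reagent) opens the terminal epoxide at CH2 and the γ-oxido sulfonium salt undergoes ylide-mediated β-elimination, a known one-carbon homologation of epoxides to allylic alcohols that leaves the carbinol centre untouched.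

Step 4
Reactants: 9 (3R)-16-[3,5-bis(benzyloxy)phenyl]hexadec-1-en-3-ol
Product: 10 {[(3R)-16-[3,5-bis(benzyloxy)phenyl]hexadec-1-en-3-yl]oxy}(tert-butyl)dimethylsilane
Conditions: TBSCl, imidazole, DMF, rt
Reagents that add atoms: tert-butyldimethylsilyl chloride, CC(C)(C)[Si](C)(C)Cl
Why: Standard silylation of a secondary alcohol turns the hydroxyl into a hindered, weakly basic ether oxygen that should stay out of the later carbenoid step.

Step 5
Reactants: 10 the silyl ether of step 4; 11 methyl vinyl ketone
Product: 12 (3E,5R)-18-[3,5-bis(benzyloxy)phenyl]-5-[(tert-butyldimethylsilyl)oxy]octadec-3-en-2-one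
Conditions: 11 (4 equiv), second-generation Hoveyda–Grubbs catalyst RuCl2(H2IMes)(=CH-C6H4-2-OiPr) (5 mol%), CH2Cl2, 40 °C
Reagents that add atoms: none
Why: Olefin cross-metathesis of a terminal alkene with an excess of the electron-poor partner should give the E-enone selectively, and the allylic silyloxy group slows homodimerisation of 10.

Step 6
Reactants: 12 the γ-silyloxy enone; 13 dibenzyl malonate
Product: 15 benzyl 6-{(1R)-14-[3,5-bis(benzyloxy)phenyl]-1-[(tert-butyldimethylsilyl)oxy]tetradecyl}-2,4-dioxocyclohexane-1-carboxylate (mixture of ring epimers and enol tautomers), via Michael adduct 14 (not isolated)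
Conditions: 13 (1.2 equiv), NaH (1.1 equiv), THF, 0 °C; then 12, 0 to 65 °C; AcOH quench
Reagents that add atoms: none
Why: Michael addition of the malonate anion to the enone followed by intramolecular Claisen condensation of the methyl ketone onto one ester is the classical route to 5-substituted cyclohexane-1,3-diones, and the preformed anion without excess base should avoid γ-deprotonation at the silyloxy-bearing centre.

Step 7
Reactants: 15 the benzyl dioxocyclohexanecarboxylate
Product: 17 5-{(1R)-1-[(tert-butyldimethylsilyl)oxy]-14-(3,5-dihydroxyphenyl)tetradecyl}cyclohexane-1,3-dione, via keto acid 16 (not isolated)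
Conditions: H2 (1 atm), Pd/C (10%), EtOAc, rt; then 50 °C
Reagents that add atoms: none
Why: Hydrogenolysis over palladium on carbon cleaves the benzyl ester and both benzyl ethers in one operation and the freed β-keto acid loses CO2 on gentle warming, while the enolised dione, the arene and the silyl ether are inert in EtOAc.

Step 8
Reactants: 17 the dione with free ring A hydroxyls
Product: 18 2-diazo-5-{(1R)-1-[(tert-butyldimethylsilyl)oxy]-14-(3,5-dihydroxyphenyl)tetradecyl}cyclohexane-1,3-dione
Conditions: 4-acetamidobenzenesulfonyl azide (1.1 equiv), Et3N (1.1 equiv), MeCN, 0 °C to rt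
Reagents that add atoms: 4-acetamidobenzenesulfonyl azide, CC(=O)Nc1ccc(cc1)S(=O)(=O)N=[N+]=[N-]
Why: Regitz diazo transfer should occur only at C2 of the 1,3-dione, the one position acidic enough (pKa about 5) to be ionised by Et3N, while the ring A phenols stay protonated and unreactive toward the sulfonyl azide.

Step 9
Reactants: 18 the 2-diazo-1,3-dione
Product: 20 macrocyclic 2-aryloxy-1,3-dione (22-membered ring: the oxygen of ring A is bonded to C2 of the cyclohexane-1,3-dione, whose C5 carries the (R)-CH(OTBS)(CH2)13 chain back to ring A; enolised in solution), via rhodium carbenoid 19 (not isolated)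
Conditions: Rh2(OAc)4 (3 mol%), 4 Å MS, ClCH2CH2Cl, 70 °C, syringe-pump addition of 18 over 12 h to a final 1 mM
Reagents that add atoms: none
Why: Dirhodium tetraacetate extrudes N2 from the diazo dione to give an electrophilic carbenoid at C2, a ring A hydroxyl adds to it to form an oxonium ylide, and proton transfer releases the catalyst and the enolised 2-aryloxy dione, so the normally nucleophilic C2 is joined to the nucleophilic phenol oxygen. The closest known reaction type is the O–H insertion of phenols and alcohols into rhodium carbenoids from 2-diazo-1,3-dicarbonyl compounds, including its ring-forming variants. The one ring closed is the 22-membered ring (four atoms of the future ring B, fourteen chain carbons, three atoms of ring A and the oxygen), closed end to end as a macro-etherification. No stereocentre is created, since C2 ends up sp2 in the enol and the remote (R) centre is not involved. The step needs O–H insertion to beat attack on carbon and ring closure to beat oligomerisation: high dilution with slow addition, two equivalent hydroxyls on ring A and the absence of hydrogen next to the carbenoid carbon should secure this. Capture by the silyl ether oxygen is disfavoured because that oxygen is hindered and weakly basic, and bridging across the six-membered ring would require an anti-Bredt bridgehead enolate.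

Step 10
Reactants: 20 the macrocyclic 2-aryloxy-1,3-dione
Product: 22 tetrakis-O-(tert-butyldimethylsilyl)gravicycle, via silyl dienol ether 21 (not isolated)
Conditions: TBSOTf (4 equiv), Et3N (6 equiv), CH2Cl2, 0 °C to rt; evaporation, pentane extraction; DDQ (1.1 equiv), 1,4-dioxane, rt
Reagents that add atoms: tert-butyldimethylsilyl triflate, CC(C)(C)[Si](C)(C)OS(=O)(=O)C(F)(F)F
Why: Silyl triflate and Et3N convert the enolised dione into the 1,3-bis(silyloxy)cyclohexa-1,3-diene (and silylate the phenol), and DDQ removes the two remaining ring hydrogens by hydride abstraction and proton loss, a standard cyclohexadiene dehydrogenation driven by aromatisation of ring B.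

Step 11
Reactants: 22 tetrakis-O-(tert-butyldimethylsilyl)gravicycle
Product: 23 gravicycle
Conditions: TBAF (5 equiv), AcOH (5 equiv), THF, 0 °C to rt, argon
Reagents that add atoms: none
Why: Fluoride cleaves the three aryl silyl ethers and the secondary benzylic silyl ether, and the AcOH buffer should protect the electron-rich polyphenol from phenoxide oxidation without ionising the benzylic alcohol.

**Compound list**

1 | 1,3-bis(benzyloxy)-5-bromobenzene | Brc1cc(OCc2ccccc2)cc(OCc2ccccc2)c1 | starting material
2 | 1,12-dibromododecane | BrCCCCCCCCCCCCBr | starting material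
3 | 3,5-bis(benzyloxy)phenylmagnesium bromide | Br[Mg]c1cc(OCc2ccccc2)cc(OCc2ccccc2)c1 | intermediate (not isolated)
4 | 1,3-bis(benzyloxy)-5-(12-bromododecyl)benzene | BrCCCCCCCCCCCCc1cc(OCc2ccccc2)cc(OCc2ccccc2)c1 | intermediate
5 | (R)-epichlorohydrin | ClC[C@H]1CO1 | starting material
6 | 12-[3,5-bis(benzyloxy)phenyl]dodecylmagnesium bromide | Br[Mg]CCCCCCCCCCCCc1cc(OCc2ccccc2)cc(OCc2ccccc2)c1 | intermediate (not isolated)
7 | (2R)-15-[3,5-bis(benzyloxy)phenyl]-1-chloropentadecan-2-ol | ClC[C@H](O)CCCCCCCCCCCCCc1cc(OCc2ccccc2)cc(OCc2ccccc2)c1 | intermediate (not isolated)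
8 | (2R)-2-{13-[3,5-bis(benzyloxy)phenyl]tridecyl}oxirane | C(CCCCCCCCCCCCc1cc(OCc2ccccc2)cc(OCc2ccccc2)c1)[C@@H]1CO1 | intermediate
9 | (3R)-16-[3,5-bis(benzyloxy)phenyl]hexadec-1-en-3-ol | C=C[C@H](O)CCCCCCCCCCCCCc1cc(OCc2ccccc2)cc(OCc2ccccc2)c1 | intermediate
10 | {[(3R)-16-[3,5-bis(benzyloxy)phenyl]hexadec-1-en-3-yl]oxy}(tert-butyl)dimethylsilane | C=C[C@H](O[Si](C)(C)C(C)(C)C)CCCCCCCCCCCCCc1cc(OCc2ccccc2)cc(OCc2ccccc2)c1 | intermediate
11 | methyl vinyl ketone | CC(=O)C=C | starting material
12 | (3E,5R)-18-[3,5-bis(benzyloxy)phenyl]-5-[(tert-butyldimethylsilyl)oxy]octadec-3-en-2-one | CC(=O)/C=C/[C@H](O[Si](C)(C)C(C)(C)C)CCCCCCCCCCCCCc1cc(OCc2ccccc2)cc(OCc2ccccc2)c1 | intermediate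
13 | dibenzyl malonate | O=C(OCc1ccccc1)CC(=O)OCc1ccccc1 | starting material
14 | dibenzyl 2-{(5R)-18-[3,5-bis(benzyloxy)phenyl]-5-[(tert-butyldimethylsilyl)oxy]-2-oxooctadecan-4-yl}propanedioate (C4 epimers) | CC(=O)CC(C(C(=O)OCc1ccccc1)C(=O)OCc1ccccc1)[C@H](O[Si](C)(C)C(C)(C)C)CCCCCCCCCCCCCc1cc(OCc2ccccc2)cc(OCc2ccccc2)c1 | intermediate (not isolated)
15 | benzyl 6-{(1R)-14-[3,5-bis(benzyloxy)phenyl]-1-[(tert-butyldimethylsilyl)oxy]tetradecyl}-2,4-dioxocyclohexane-1-carboxylate (ring epimers, drawn as the diketo form) | O=C1CC(=O)C(C(=O)OCc2ccccc2)C(C1)[C@H](O[Si](C)(C)C(C)(C)C)CCCCCCCCCCCCCc1cc(OCc2ccccc2)cc(OCc2ccccc2)c1 | intermediate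
16 | 6-{(1R)-1-[(tert-butyldimethylsilyl)oxy]-14-(3,5-dihydroxyphenyl)tetradecyl}-2,4-dioxocyclohexane-1-carboxylic acid | O=C1CC(=O)C(C(=O)O)C(C1)[C@H](O[Si](C)(C)C(C)(C)C)CCCCCCCCCCCCCc1cc(O)cc(O)c1 | intermediate (not isolated)
17 | 5-{(1R)-1-[(tert-butyldimethylsilyl)oxy]-14-(3,5-dihydroxyphenyl)tetradecyl}cyclohexane-1,3-dione | O=C1CC(=O)CC(C1)[C@H](O[Si](C)(C)C(C)(C)C)CCCCCCCCCCCCCc1cc(O)cc(O)c1 | intermediate
18 | 2-diazo-5-{(1R)-1-[(tert-butyldimethylsilyl)oxy]-14-(3,5-dihydroxyphenyl)tetradecyl}cyclohexane-1,3-dione | [N-]=[N+]=C1C(=O)CC(CC1=O)[C@H](O[Si](C)(C)C(C)(C)C)CCCCCCCCCCCCCc1cc(O)cc(O)c1 | intermediate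
19 | dirhodium tetraacetate carbenoid at C2 of the dione of 18 (acetate bridges drawn as terminal acetates) | CC(=O)O[Rh](OC(C)=O)(=C1C(=O)CC(CC1=O)[C@H](O[Si](C)(C)C(C)(C)C)CCCCCCCCCCCCCc1cc(O)cc(O)c1)[Rh](OC(C)=O)OC(C)=O | intermediate (not isolated)
20 | macrocyclic 2-aryloxy-1,3-dione: O-(tert-butyldimethylsilyl)gravicycle with ring B as a cyclohexane-1,3-dione bearing the ring A oxygen at C2 (drawn as the diketo form) | Oc1cc2cc(c1)OC1C(=O)CC(CC1=O)[C@H](O[Si](C)(C)C(C)(C)C)CCCCCCCCCCCCC2 | intermediate
21 | tris-silylated macrocycle: ring A silyl ether and ring B as the 2-aryloxy-1,3-bis(silyloxy)cyclohexa-1,3-diene (both epimers at the sp3 ring CH) | CC(C)(C)[Si](C)(C)Oc1cc2cc(c1)OC1=C(O[Si](C)(C)C(C)(C)C)CC(C=C1O[Si](C)(C)C(C)(C)C)[C@H](O[Si](C)(C)C(C)(C)C)CCCCCCCCCCCCC2 | intermediate (not isolated)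
22 | tetrakis-O-(tert-butyldimethylsilyl)gravicycle | CC(C)(C)[Si](C)(C)Oc1cc2cc(c1)Oc1c(O[Si](C)(C)C(C)(C)C)cc(cc1O[Si](C)(C)C(C)(C)C)[C@H](O[Si](C)(C)C(C)(C)C)CCCCCCCCCCCCC2 | intermediate
23 | gravicycle, (R) at the carbinol | Oc1cc2cc(c1)Oc1c(O)cc(cc1O)[C@H](O)CCCCCCCCCCCCC2 | target

**Step count and risks**

Total step count: 11. Longest linear sequence: 11 steps (1 to 23).

Steps most likely to fail:

Step 9. Intermolecular O–H insertion (oligomers), capture of the carbenoid by traces of water, or attack on a ring A carbon may outrun closure of the 22-membered ring. The fallback makes the same ether bond on an aromatic ring B by an intramolecular Ullmann coupling; it sets out from 4 and returns at 23. The lithium enolate of 1-(4-bromo-3,5-dimethoxyphenyl)ethanone (LiN(iPr)2, THF/DMPU, −78 °C) would be alkylated with 4 (NaI) to give 14-[3,5-bis(benzyloxy)phenyl]-1-(4-bromo-3,5-dimethoxyphenyl)tetradecan-1-one F1. BCl3 with pentamethylbenzene (CH2Cl2, −78 °C) would remove the two benzyl groups to give 1-(4-bromo-3,5-dimethoxyphenyl)-14-(3,5-dihydroxyphenyl)tetradecan-1-one F2. CuI, N,N-dimethylglycine and Cs2CO3 in 1,4-dioxane at high dilution (110 °C) would close the diaryl ether, the bromide being activated by the para acyl group, to give the macrocyclic ketone O,O-dimethyl ether F3. BBr3 (CH2Cl2) would cleave the methyl ethers to the macrocyclic triphenol ketone F4. Asymmetric transfer hydrogenation with RuCl[(R,R)-TsDPEN](p-cymene) in HCO2H/Et3N would then give the (R)-alcohol 23.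

Step 10. Enol silylation may stay incomplete, or DDQ may over-oxidise the benzylic positions once ring B is aromatic. The fallback sets out from 20 and returns at 23. A direct aerobic palladium-catalysed dehydrogenation of the enolised dione (Pd(OCOCF3)2, 2-(dimethylamino)pyridine, TsOH, O2, DMSO, 80 °C; palladium enolate formation and β-hydride elimination) would give O-(tert-butyldimethylsilyl)gravicycle F5 without any silyl dienol ether. TBAF/AcOH as in step 11 would then give 23.

Step 6. Base may deprotonate the γ-position of the enone (loss of configuration or elimination) before conjugate addition, or the Claisen ring closure may stay incomplete. The fallback sets out from 12 and returns at 17. A Mukaiyama–Michael addition of 1-(benzyloxy)-1-(trimethylsilyloxy)ethene under Me3SiOTf catalysis (CH2Cl2, −78 °C; aqueous work-up) consumes the enone without base and would give benzyl (4R)-17-[3,5-bis(benzyloxy)phenyl]-4-[(tert-butyldimethylsilyl)oxy]-3-(2-oxopropyl)heptadecanoate F6. KOtBu in THF would cyclise this 5-oxohexanoate directly to 5-{(1R)-14-[3,5-bis(benzyloxy)phenyl]-1-[(tert-butyldimethylsilyl)oxy]tetradecyl}cyclohexane-1,3-dione F7. Hydrogenolysis (H2, Pd/C, EtOAc) would then give 17.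

**Further compounds**

F1 | step 9 | 14-[3,5-bis(benzyloxy)phenyl]-1-(4-bromo-3,5-dimethoxyphenyl)tetradecan-1-one | COc1cc(cc(OC)c1Br)C(=O)CCCCCCCCCCCCCc1cc(OCc2ccccc2)cc(OCc2ccccc2)c1
F2 | step 9 | 1-(4-bromo-3,5-dimethoxyphenyl)-14-(3,5-dihydroxyphenyl)tetradecan-1-one | COc1cc(cc(OC)c1Br)C(=O)CCCCCCCCCCCCCc1cc(O)cc(O)c1
F3 | step 9 | macrocyclic ketone, ring B O,O-dimethyl ether (gravicycle skeleton with C=O in place of the carbinol) | Oc1cc2cc(c1)Oc1c(OC)cc(cc1OC)C(=O)CCCCCCCCCCCCC2
F4 | step 9 | macrocyclic triphenol ketone (gravicycle with C=O in place of the carbinol) | Oc1cc2cc(c1)Oc1c(O)cc(cc1O)C(=O)CCCCCCCCCCCCC2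
F5 | step 10 | O-(tert-butyldimethylsilyl)gravicycle (silyl ether at the carbinol) | Oc1cc2cc(c1)Oc1c(O)cc(cc1O)[C@H](O[Si](C)(C)C(C)(C)C)CCCCCCCCCCCCC2
F6 | step 6 | benzyl (4R)-17-[3,5-bis(benzyloxy)phenyl]-4-[(tert-butyldimethylsilyl)oxy]-3-(2-oxopropyl)heptadecanoate (C3 epimers) | CC(=O)CC(CC(=O)OCc1ccccc1)[C@H](O[Si](C)(C)C(C)(C)C)CCCCCCCCCCCCCc1cc(OCc2ccccc2)cc(OCc2ccccc2)c1
F7 | step 6 | 5-{(1R)-14-[3,5-bis(benzyloxy)phenyl]-1-[(tert-butyldimethylsilyl)oxy]tetradecyl}cyclohexane-1,3-dione | O=C1CC(=O)CC(C1)[C@H](O[Si](C)(C)C(C)(C)C)CCCCCCCCCCCCCc1cc(OCc2ccccc2)cc(OCc2ccccc2)c1
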